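The runs come from a simulation for substances that don't exist, and the scatter is random.

In a one-step world the substrate passes straight to over-reaction product, so the final reading of over-reaction product equals the charge; the last readings of the earlier runs fall short of it.

| flask | substrate | catalyst | remark | time |
|---|---|---|---|---|
| north-west | 2 mM (fed, over 10 s) | 27 µM | run made earlier |  |
| north-east | 2 mM (fed, over 10 s) | 42 µM | run made earlier |  |
| east | 4 mM (fed, over 10 s) | 19 µM | run made earlier |  |
| flask | 2.0 mM (fed, over 10 s) | 19 µM |  | 15 min |

- north-west (time / min: substrate / %, over-reaction product / %, target / %): 0.667: 1.2, 31.2, 48.7; 1.33: 0, 56.9, 24.0; 2.00: 0, 69.2, 11.9; 3.00: 0, 77.0, 4.5; 5.00: 0, 80.0, 0.6; 10.0: 0.6, 81.1, 0.1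
- north-east (time / min: substrate / %, over-reaction product / %, target / %): 0.667: 0.6, 35.6, 49.9; 1.33: 0, 61.6, 24.7; 2.00: 0.8, 74.6, 12.0; 3.00: 0, 81.2, 4.4; 5.00: 0, 84.5, 0.4; 10.0: 1.2, 86.3, 0
- east (time / min: substrate / %, over-reaction product / %, target / %): 0.833: 0.7, 29.9, 31.4; 2.50: 0.4, 55.3, 4.8; 4.00: 0, 60.1, 1.2; 6.00: 0, 61.4, 0; 10.0: 1.4, 61.1, 0.7

(scatter of a reading: 0.5 percentage points)

- the earlier runs were read with a standard deviation of 0.5 percentage points
- the reaction counts as stopped when no species that holds the substrate changes by six tenths of a point or more over the second half of the time

* the state of affairs at 15 min: stopped, and by what, or still going (no working catalyst is left / it is still moving / all of the substrate has reacted)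
* share of the substrate used up at 15 min
* over-reaction product at 15 min, in percent of the substrate charged

**Step one.** Define the loading ρ (the usual catalyst loading) as catalyst over substrate charged, and the missing share M as the charge absent from the last over-reaction product reading, once target and substrate read near zero. The east run has ρ = 0.475% and M = 38.9%, the north-west run 1.35% and 18.9%, and the north-east run 2.10% and 13.7%, so M falls as ρ rises.

**Step two.** The flask shares its catalyst with the east run and its substrate with the north-west run. Taken as a copy of the east run, it ends at 61.1% over-reaction product; taken as a copy of the north-west run, at 81.1%. The flask's loading, 0.950%, lies above that of the east run and below that of the north-west run, so on the fall of M read in step one its M is expected between theirs.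

**Step three.** In logarithms, ρ rises by 0.454 from the east run to the north-west run and M falls by 0.313, which reads, within the scatter of those two last samples, as the loss order n = 0.691, the fall in the logarithm of M per unit rise in that of ρ. The flask has twice the east loading, so my reckoning gives M = 24.1%.

**Step four.** The forecast says all of the substrate has reacted, conversion 100% and over-reaction product 76%, on the ground that “The loss scales with catalyst/substrate ratio”.

**Result.** In the flask at 15 min, all of the substrate has reacted; conversion is 100% and over-reaction product 75.5%.

    substrate + target → side product (k = 17.0 M⁻¹ s⁻¹)
    target → over-reaction product (k = 0.0180 s⁻¹)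
    substrate + catalyst → catalyst + target (k = 4200 M⁻¹ s⁻¹)

The flask's missing share is side product, 24.5%, against 24.1% from n. The same flask with 0.011 mM catalyst has loading 0.550%, where n gives 35.2% and that neighbour flask ends with 32.9% side product. The flask itself has come to rest: over the second half of its time no share moves by more than 0.031 percentage points. At 150 min, ten times the time, the flask still holds 75.5% over-reaction product and 24.5% side product.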